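**Retrosynthetic overview**

1. The target is reached by global deprotection of a fully protected dihydrobenzofuran: four pivalates are removed with i-Bu2AlH, then five benzyl ethers and a C8–Br cap by hydrogenolysis.
2. Key disconnection: the C2–C3 bond of the dihydrofuran ring, closed by cobalt-metalloradical 1,5-C–H alkylation of an aryl alkyl ether N-tosylhydrazone. The enabling feature is that C2–H is α to ring oxygen O1 and 1,5 to benzylic C3 (C3–C3a–C7a–O1–C2). C3 is the former formyl carbon of phloroglucinaldehyde, and the other ortho oxygen (on C4) carries a pivalate with no α-C–H.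
3. The ether precursor comes from a Mitsunobu reaction of 2-hydroxy-4,6-bis(pivaloyloxy)benzaldehyde with an (R)-2,2-diarylethanol.
4. The diarylmethine centre comes from stereoinvertive Friedel–Crafts opening of a CBS-derived (R)-aryloxirane by C6–H of C8-bromo-capped penta-O-benzyl-(+)-epicatechin.
5. Ring order: both flavan rings come intact from (+)-epicatechin (2S,3S); the dihydrofuran ring is the only ring built and is closed last, creating C2 (S).

Key step: step 11

Assumption: (+)-epicatechin (2S,3S) is taken as a purchasable chiral-pool compound (it is also reachable by C2 epimerization of (+)-catechin).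
Remark: [Co(P*)] is the divalent cobalt complex of the D2-symmetric chiral porphyrin 5,15-bis(3,5-di-tert-butylphenyl)-10,20-bis[2,6-bis(2,2-dimethylcyclopropane-1-carboxamido)phenyl]porphyrin with homochiral amide arms; both antipodes are accessible.

**Route**

Step 1
Reactants: 1 (+)-epicatechin
Product: 2 5,7,3',4'-tetra-O-benzyl-(+)-epicatechin
Conditions: BnBr (4.4 equiv), K2CO3, DMF, 0 °C → rt
Reagents that add atoms: benzyl bromide, BrCc1ccccc1
Why: Williamson etherification of the four phenols with a carbonate base should leave the secondary C3 alcohol and both stereocentres untouched.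

Step 2
Reactants: 2 5,7,3',4'-tetra-O-benzyl-(+)-epicatechin
Product: 3 8-bromo-5,7,3',4'-tetra-O-benzyl-(+)-epicatechin
Conditions: NBS (1.0 equiv), CH2Cl2, −78 °C → rt
Reagents that add atoms: N-bromosuccinimide, O=C1CCC(=O)N1Br
Why: Electrophilic aromatic bromination of the phloroglucinol-type ring A should occur at the less hindered C8, capping it so that later Friedel–Crafts chemistry must go to C6.

Step 3
Reactants: 3 8-bromo-5,7,3',4'-tetra-O-benzyl-(+)-epicatechin
Product: 4 8-bromo-3,5,7,3',4'-penta-O-benzyl-(+)-epicatechin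
Conditions: NaH, BnBr, n-Bu4NI (cat.), DMF, 0 °C → rt
Reagents that add atoms: benzyl bromide, BrCc1ccccc1
Why: Williamson benzylation of the C3 alkoxide masks the last hydroxyl, which would otherwise compete in the epoxide opening and in the Mitsunobu step.

Step 4
Reactants: 5 2-chloro-1-(3,4-dihydroxyphenyl)ethan-1-one
Product: 6 4-(chloroacetyl)-1,2-phenylene bis(2,2-dimethylpropanoate)
Conditions: PivCl (2.2 equiv), i-Pr2NEt, CH2Cl2, 0 °C
Reagents that add atoms: pivaloyl chloride, CC(C)(C)C(Cl)=O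
Why: O-acylation of the catechol with a hindered base gives electron-withdrawing, base-tolerant esters that later disfavour benzylic ionization.

Step 5
Reactants: 6 4-(chloroacetyl)-1,2-phenylene bis(2,2-dimethylpropanoate)
Product: 7 4-[(1R)-2-chloro-1-hydroxyethyl]-1,2-phenylene bis(2,2-dimethylpropanoate)
Conditions: (R)-2-methyl-CBS-oxazaborolidine (10 mol%), BH3·SMe2, THF, −20 °C
Reagents that add atoms: none
Why: CBS reduction should deliver hydride under catalyst control (aryl as the large group, CH2Cl as the small group) to set the (R)-carbinol, as for 2-chloroacetophenone.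

Step 6
Reactants: 7 4-[(1R)-2-chloro-1-hydroxyethyl]-1,2-phenylene bis(2,2-dimethylpropanoate)
Product: 8 4-[(2R)-oxiran-2-yl]-1,2-phenylene bis(2,2-dimethylpropanoate)
Conditions: NaH, THF, 0 °C
Reagents that add atoms: none
Why: Intramolecular Williamson closure (3-exo-tet) displaces chloride at the CH2 carbon, so the carbinol configuration is retained and should outrun acyl transfer from the hindered pivalates.

Step 7
Reactants: 4 8-bromo-3,5,7,3',4'-penta-O-benzyl-(+)-epicatechin; 8 4-[(2R)-oxiran-2-yl]-1,2-phenylene bis(2,2-dimethylpropanoate)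
Product: 9 (2R)-2-[3,4-bis(pivaloyloxy)phenyl]-2-[8-bromo-penta-O-benzyl-(+)-epicatechin-6-yl]ethan-1-ol
Conditions: HFIP/CH2Cl2 (3:1), 0 °C → rt
Reagents that add atoms: none
Why: In this Friedel–Crafts-type arylative epoxide opening, C6 (the only free position of ring A) should attack the benzylic carbon of the HFIP-activated epoxide from the rear in a borderline SN2 process, the two pivaloyloxy groups disfavouring a free cation, so the epoxide centre is inverted to the required diarylmethine configuration (the descriptor stays R through a priority change).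

Step 8
Reactants: 10 2,4,6-trihydroxybenzaldehyde
Product: 11 2-hydroxy-4,6-bis(pivaloyloxy)benzaldehyde
Conditions: PivCl (2.05 equiv), Et3N, CH2Cl2, −20 → 0 °C
Reagents that add atoms: pivaloyl chloride, CC(C)(C)C(Cl)=O
Why: Acylation should take the para hydroxyl and one ortho hydroxyl and stop before the last one, which is hydrogen-bonded to the formyl group and flanked on both sides.

Step 9
Reactants: 9 (2R)-2,2-diarylethanol; 11 2-hydroxy-4,6-bis(pivaloyloxy)benzaldehyde
Product: 12 2-{(2R)-2-[3,4-bis(pivaloyloxy)phenyl]-2-[8-bromo-penta-O-benzyl-(+)-epicatechin-6-yl]ethoxy}-4,6-bis(pivaloyloxy)benzaldehyde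
Conditions: PPh3, DIAD, THF, 0 °C → rt
Reagents that add atoms: none
Why: Mitsunobu etherification of the acidic salicylaldehyde-type phenol with the primary alcohol forms the aryl–O–CH2 bond without touching the adjacent diarylmethine centre or the esters.

Step 10
Reactants: 12 aldehyde ether
Product: 13 (E)-N-tosylhydrazone of 12
Conditions: TsNHNH2, MeOH/THF, rt
Reagents that add atoms: p-toluenesulfonyl hydrazide, Cc1ccc(cc1)S(=O)(=O)NN
Why: Condensation of the aryl aldehyde with the weakly nucleophilic sulfonyl hydrazide gives the hydrazone under neutral conditions that spare the pivalates.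

Step 11
Reactants: 13 (E)-N-tosylhydrazone
Product: 15 (2S)-2-{(R)-[3,4-bis(pivaloyloxy)phenyl][8-bromo-penta-O-benzyl-(+)-epicatechin-6-yl]methyl}-2,3-dihydrobenzofuran-4,6-diyl bis(2,2-dimethylpropanoate), via aryldiazomethane 14 (not isolated)
Conditions: [Co(P*)] (3 mol%), Cs2CO3 (2 equiv), 1,4-dioxane, 40 °C
Reagents that add atoms: none
Why: Cs2CO3 converts 13 by Bamford–Stevens fragmentation into aryldiazomethane 14, which the divalent cobalt metalloradical activates with loss of N2 to an α-cobalt benzyl radical (a trivalent cobalt carbene radical) at C3; this abstracts one hydrogen of the O–CH2 group by 1,5-hydrogen atom transfer through a six-membered transition state, and the resulting α-oxyalkyl radical at C2 attacks C3 with homolytic release of the catalyst, forming the C2–C3 bond. The closest known reaction type is cobalt-metalloradical intramolecular C–H alkylation with aryldiazomethanes generated in situ from aldehyde N-tosylhydrazones (2-substituted indolines and related five-membered rings), the radical counterpart of carbene 1,5-insertion into α-oxy C–H bonds that gives 2,3-dihydrobenzofurans. The dihydrofuran ring closes in a 5-exo-tet radical substitution at C3, formally a 1,5-C–H insertion. The new C2 stereocentre is set by the chiral cavity of the amidoporphyrin, which decides which diastereotopic hydrogen is abstracted and from which face the C2 radical recombines; the ligand antipode is chosen to give 2S and to be matched with the existing (R)-diarylmethine centre. The step needs site selectivity for the O–CH2 hydrogens over the doubly benzylic methine hydrogen (a 1,6-transfer) and over the other ortho substituent, which the six-membered transfer geometry with α-oxygen activation, the shielding of the methine by its two aryl groups and the ortho pivalate lacking any α-C–H should secure. Slow base-mediated release of 14 keeps the diazo concentration low and should suppress azine and stilbene formation.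

Step 12
Reactants: 15 protected dihydrobenzofuran
Product: 16 tetraphenol (all four pivalates removed; benzyl ethers and C8–Br retained)
Conditions: i-Bu2AlH (excess), CH2Cl2, −78 °C; aq. citric acid
Reagents that add atoms: none
Why: Reductive cleavage of the four aryl pivalates under non-basic, non-hydrolytic conditions frees the phenols without risk to the stereocentres or the benzyl ethers.

Step 13
Reactants: 16 tetraphenol
Product: 17 CNP0161875.1 (target)
Conditions: H2 (1 atm), Pd(OH)2/C, NaOAc, THF/MeOH, rt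
Reagents that add atoms: none
Why: Hydrogenolysis should cleave the five benzyl ethers and the C8–Br cap in one operation, while the flavan C2–O1 bond and the non-benzylic C2–O bond of the dihydrobenzofuran persist under these mild, acetate-buffered conditions.

**Compound list**

1 | (+)-epicatechin, (2S,3S)-2-(3,4-dihydroxyphenyl)chromane-3,5,7-triol | c1c(O)cc2O[C@@H](c3ccc(O)c(O)c3)[C@@H](O)Cc2c1O | starting material
2 | (2S,3S)-5,7-bis(benzyloxy)-2-[3,4-bis(benzyloxy)phenyl]chroman-3-ol | c1c(OCc2ccccc2)cc2O[C@@H](c3ccc(OCc4ccccc4)c(OCc4ccccc4)c3)[C@@H](O)Cc2c1OCc1ccccc1 | intermediate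
3 | (2S,3S)-5,7-bis(benzyloxy)-2-[3,4-bis(benzyloxy)phenyl]-8-bromochroman-3-ol | c1c(OCc2ccccc2)c(Br)c2O[C@@H](c3ccc(OCc4ccccc4)c(OCc4ccccc4)c3)[C@@H](O)Cc2c1OCc1ccccc1 | intermediate
4 | (2S,3S)-3,5,7-tris(benzyloxy)-2-[3,4-bis(benzyloxy)phenyl]-8-bromochromane | c1c(OCc2ccccc2)c(Br)c2O[C@@H](c3ccc(OCc4ccccc4)c(OCc4ccccc4)c3)[C@@H](OCc3ccccc3)Cc2c1OCc1ccccc1 | intermediate
5 | 2-chloro-1-(3,4-dihydroxyphenyl)ethan-1-one | O=C(CCl)c1ccc(O)c(O)c1 | starting material
6 | 4-(chloroacetyl)-1,2-phenylene bis(2,2-dimethylpropanoate) | O=C(CCl)c1ccc(OC(=O)C(C)(C)C)c(OC(=O)C(C)(C)C)c1 | intermediate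
7 | 4-[(1R)-2-chloro-1-hydroxyethyl]-1,2-phenylene bis(2,2-dimethylpropanoate) | O[C@@H](CCl)c1ccc(OC(=O)C(C)(C)C)c(OC(=O)C(C)(C)C)c1 | intermediate
8 | 4-[(2R)-oxiran-2-yl]-1,2-phenylene bis(2,2-dimethylpropanoate) | C1O[C@@H]1c1ccc(OC(=O)C(C)(C)C)c(OC(=O)C(C)(C)C)c1 | intermediate
9 | (2R)-2-[3,4-bis(pivaloyloxy)phenyl]-2-{(2S,3S)-3,5,7-tris(benzyloxy)-2-[3,4-bis(benzyloxy)phenyl]-8-bromochroman-6-yl}ethan-1-ol | OC[C@H](c1ccc(OC(=O)C(C)(C)C)c(OC(=O)C(C)(C)C)c1)c1c(OCc2ccccc2)c(Br)c2O[C@@H](c3ccc(OCc4ccccc4)c(OCc4ccccc4)c3)[C@@H](OCc3ccccc3)Cc2c1OCc1ccccc1 | intermediate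
10 | 2,4,6-trihydroxybenzaldehyde | O=Cc1c(O)cc(O)cc1O | starting material
11 | 2-hydroxy-4,6-bis(pivaloyloxy)benzaldehyde (4-formyl-5-hydroxy-1,3-phenylene bis(2,2-dimethylpropanoate)) | O=Cc1c(O)cc(OC(=O)C(C)(C)C)cc1OC(=O)C(C)(C)C | intermediate
12 | 2-[(2R)-2,2-diarylethoxy]-4,6-bis(pivaloyloxy)benzaldehyde (aryl groups as in 9) | O=Cc1c(OC[C@H](c2ccc(OC(=O)C(C)(C)C)c(OC(=O)C(C)(C)C)c2)c2c(OCc3ccccc3)c(Br)c3O[C@@H](c4ccc(OCc5ccccc5)c(OCc5ccccc5)c4)[C@@H](OCc4ccccc4)Cc3c2OCc2ccccc2)cc(OC(=O)C(C)(C)C)cc1OC(=O)C(C)(C)C | intermediate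
13 | (E)-N-tosylhydrazone of 12 | Cc1ccc(cc1)S(=O)(=O)N/N=C/c1c(OC[C@H](c2ccc(OC(=O)C(C)(C)C)c(OC(=O)C(C)(C)C)c2)c2c(OCc3ccccc3)c(Br)c3O[C@@H](c4ccc(OCc5ccccc5)c(OCc5ccccc5)c4)[C@@H](OCc4ccccc4)Cc3c2OCc2ccccc2)cc(OC(=O)C(C)(C)C)cc1OC(=O)C(C)(C)C | intermediate
14 | aryldiazomethane derived from 13 | [N-]=[N+]=Cc1c(OC[C@H](c2ccc(OC(=O)C(C)(C)C)c(OC(=O)C(C)(C)C)c2)c2c(OCc3ccccc3)c(Br)c3O[C@@H](c4ccc(OCc5ccccc5)c(OCc5ccccc5)c4)[C@@H](OCc4ccccc4)Cc3c2OCc2ccccc2)cc(OC(=O)C(C)(C)C)cc1OC(=O)C(C)(C)C | intermediate (not isolated)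
15 | (2S)-2-{(R)-[3,4-bis(pivaloyloxy)phenyl][(2S,3S)-3,5,7-tris(benzyloxy)-2-(3,4-bis(benzyloxy)phenyl)-8-bromochroman-6-yl]methyl}-2,3-dihydrobenzofuran-4,6-diyl bis(2,2-dimethylpropanoate) | CC(C)(C)C(=O)Oc1cc(OC(=O)C(C)(C)C)c2c(c1)O[C@H]([C@H](c1ccc(OC(=O)C(C)(C)C)c(OC(=O)C(C)(C)C)c1)c1c(OCc3ccccc3)c(Br)c3O[C@@H](c4ccc(OCc5ccccc5)c(OCc5ccccc5)c4)[C@@H](OCc4ccccc4)Cc3c1OCc1ccccc1)C2 | intermediate
16 | (2S)-2-{(R)-(3,4-dihydroxyphenyl)[(2S,3S)-3,5,7-tris(benzyloxy)-2-(3,4-bis(benzyloxy)phenyl)-8-bromochroman-6-yl]methyl}-2,3-dihydrobenzofuran-4,6-diol | Oc1cc(O)c2c(c1)O[C@H]([C@H](c1ccc(O)c(O)c1)c1c(OCc3ccccc3)c(Br)c3O[C@@H](c4ccc(OCc5ccccc5)c(OCc5ccccc5)c4)[C@@H](OCc4ccccc4)Cc3c1OCc1ccccc1)C2 | intermediate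
17 | CNP0161875.1, (2S)-2-{(R)-(3,4-dihydroxyphenyl)[(2S,3S)-2-(3,4-dihydroxyphenyl)-3,5,7-trihydroxychroman-6-yl]methyl}-2,3-dihydrobenzofuran-4,6-diol | Oc1cc(O)c2c(c1)O[C@H]([C@H](c1ccc(O)c(O)c1)c1c(O)cc3c(c1O)C[C@H](O)[C@H](c1ccc(O)c(O)c1)O3)C2 | target

**Step count**

Total steps: 13. Longest linear sequence: 9 steps (steps 1, 2, 3, 7, 9, 10, 11, 12, 13; the epoxide branch through steps 4, 5, 6 is equally long).

**Steps most likely to fail**

Step 7. The epoxide may ionize to a free benzylic cation, which would erode the inversion and open the way to rearrangement into an arylacetaldehyde. Alternatively, attack by the hindered, bromine-deactivated C6 position may be too slow. The fallback sets the diarylmethine centre by catalyst-controlled conjugate arylation and runs from 4 back to 9. Vilsmeier–Haack formylation of 4 (POCl3, DMF) at C6 should give the 6-carbaldehyde F1. Henry condensation (MeNO2, NH4OAc) should give the (E)-nitroalkene F2. The aryl donor, 2-[3,4-bis(pivaloyloxy)phenyl]-4,4,5,5-tetramethyl-1,3,2-dioxaborolane F3, would be made by pivaloylation of commercial 4-(4,4,5,5-tetramethyl-1,3,2-dioxaborolan-2-yl)benzene-1,2-diol. Hayashi–Miyaura 1,4-addition of F3 to F2 ([RhCl(C2H4)2]2, chiral bicyclic diene ligand, catalytic KOH, dioxane/H2O) should give the (R)-2,2-diaryl-1-nitroethane F4, the diene antipode fixing the centre. NaNO2/AcOH/DMSO should convert the primary nitro group into the diarylacetic acid F5, and BH3·THF should reduce F5 to 9.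

Step 11. Hydrogen abstraction may occur at the diarylmethine C–H (leading to a six-membered ring), facial control at C2 may be poor if catalyst and substrate are mismatched, or the carbene may dimerize. The fallback forms the same C2–C3 bond photochemically and runs from 12 back to 15. Irradiation of aldehyde 12 (365 nm, degassed benzene) should trigger a Norrish–Yang-type cyclization: the excited formyl group abstracts a δ-hydrogen from the O–CH2 group and the 1,5-biradical collapses to the 3-hydroxy-2,3-dihydrobenzofuran F6. The isomers with the C2 configuration of 15 would be separated and carried on. Treatment with 1,1'-thiocarbonyldiimidazole should give the O-(imidazol-1-ylthiocarbonyl) derivative F7, and Barton–McCombie deoxygenation (Bu3SnH, AIBN, toluene, 80 °C) should give 15.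

Step 9. The oxyphosphonium intermediate at the hindered CH2 may undergo β-elimination or participation by the electron-rich neighbouring aryl ring instead of SN2 displacement by the phenoxide. The fallback replaces in situ activation by a preformed electrophile and runs from 9 back to 12. MsCl/Et3N should convert 9 into the methanesulfonate F8, and Williamson displacement by the caesium phenoxide of 11 (Cs2CO3, DMF, 50 °C) should give 12.

**Further compounds**

F1 | step 7 | (2S,3S)-3,5,7-tris(benzyloxy)-2-[3,4-bis(benzyloxy)phenyl]-8-bromochromane-6-carbaldehyde | O=Cc1c(OCc2ccccc2)c(Br)c2O[C@@H](c3ccc(OCc4ccccc4)c(OCc4ccccc4)c3)[C@@H](OCc3ccccc3)Cc2c1OCc1ccccc1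
F2 | step 7 | (2S,3S)-3,5,7-tris(benzyloxy)-2-[3,4-bis(benzyloxy)phenyl]-8-bromo-6-[(E)-2-nitrovinyl]chromane | [O-][N+](=O)/C=C/c1c(OCc2ccccc2)c(Br)c2O[C@@H](c3ccc(OCc4ccccc4)c(OCc4ccccc4)c3)[C@@H](OCc3ccccc3)Cc2c1OCc1ccccc1
F3 | step 7 | 2-[3,4-bis(pivaloyloxy)phenyl]-4,4,5,5-tetramethyl-1,3,2-dioxaborolane | CC(C)(C)C(=O)Oc1ccc(cc1OC(=O)C(C)(C)C)B1OC(C)(C)C(C)(C)O1
F4 | step 7 | (R)-2-[3,4-bis(pivaloyloxy)phenyl]-2-[8-bromo-penta-O-benzyl-(+)-epicatechin-6-yl]-1-nitroethane | [O-][N+](=O)C[C@H](c1ccc(OC(=O)C(C)(C)C)c(OC(=O)C(C)(C)C)c1)c1c(OCc2ccccc2)c(Br)c2O[C@@H](c3ccc(OCc4ccccc4)c(OCc4ccccc4)c3)[C@@H](OCc3ccccc3)Cc2c1OCc1ccccc1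
F5 | step 7 | (R)-2-[3,4-bis(pivaloyloxy)phenyl]-2-[8-bromo-penta-O-benzyl-(+)-epicatechin-6-yl]acetic acid | OC(=O)[C@H](c1ccc(OC(=O)C(C)(C)C)c(OC(=O)C(C)(C)C)c1)c1c(OCc2ccccc2)c(Br)c2O[C@@H](c3ccc(OCc4ccccc4)c(OCc4ccccc4)c3)[C@@H](OCc3ccccc3)Cc2c1OCc1ccccc1
F6 | step 11 | 3-hydroxy derivative of 15 (C3 epimers, C2 as in 15) | CC(C)(C)C(=O)Oc1cc(OC(=O)C(C)(C)C)c2c(c1)O[C@H]([C@H](c1ccc(OC(=O)C(C)(C)C)c(OC(=O)C(C)(C)C)c1)c1c(OCc3ccccc3)c(Br)c3O[C@@H](c4ccc(OCc5ccccc5)c(OCc5ccccc5)c4)[C@@H](OCc4ccccc4)Cc3c1OCc1ccccc1)C2O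
F7 | step 11 | O-(1H-imidazol-1-ylthiocarbonyl) derivative of F6 | CC(C)(C)C(=O)Oc1cc(OC(=O)C(C)(C)C)c2c(c1)O[C@H]([C@H](c1ccc(OC(=O)C(C)(C)C)c(OC(=O)C(C)(C)C)c1)c1c(OCc3ccccc3)c(Br)c3O[C@@H](c4ccc(OCc5ccccc5)c(OCc5ccccc5)c4)[C@@H](OCc4ccccc4)Cc3c1OCc1ccccc1)C2OC(=S)n1ccnc1
F8 | step 9 | methanesulfonate of alcohol 9 | CS(=O)(=O)OC[C@H](c1ccc(OC(=O)C(C)(C)C)c(OC(=O)C(C)(C)C)c1)c1c(OCc2ccccc2)c(Br)c2O[C@@H](c3ccc(OCc4ccccc4)c(OCc4ccccc4)c3)[C@@H](OCc3ccccc3)Cc2c1OCc1ccccc1
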